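The flask may be read up to 2.0 min, so we turn the question round: for the best moment to sit at that limit, single product would have to be still rising there.

| flask | substrate | gas | remark | time |
|---|---|---|---|---|
| south-west | 0.13 mM | 0.038 mM (held) | run made earlier |  |
| north-west | 0.30 mM | 0.038 mM (held) | run made earlier |  |
| flask | 0.20 mM | 0.038 mM (held) |  | 2.0 min |

| run | time / s | single product / % |
|---|---|---|
| south-west | 12.0 | 39.0 |
| south-west | 15.0 | 45.1 |
| south-west | 20.0 | 50.2 |
| south-west | 30.0 | 60.1 |
| south-west | 40.0 | 61.9 |
| south-west | 50.0 | 63.1 |
| south-west | 80.0 | 56.2 |
| north-west | 12.0 | 33.8 |
| north-west | 15.0 | 40.6 |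
| north-west | 20.0 | 44.9 |
| north-west | 30.0 | 47.8 |
| north-west | 40.0 | 52.1 |
| north-west | 50.0 | 49.6 |
| north-west | 80.0 | 45.6 |

(standard deviation of a reading: 1 percentage point)

1. the moment within 2.0 min at which there is most single product
2. the amount of single product, in percent of the substrate charged, at that time

- at the start none of the gas is in solution

The nearer run, south-west, shows the opposite: it reads 63.1 % at 50.0 s but 56.2 % at 80.0 s, which is earlier than the limit. From these two readings we take our own measure: at that pace single product halves in 2.99 min, its loss half-life, a reading that carries the scatter of both points. Counted from 50.0 s, the limit lies 0.390 loss half-lives on, so we expect the flask to pass its peak inside the window and to be falling at the limit.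

The forecast puts the peak at 0.72 min (range 0.55 min to 0.9 min) with 57 % (54 % to 60 %), and holds that “the 2.0 min limit doesn't bind”.

The flask gives 56.2 % at 0.733 min, inside both ranges.

    2 substrate → homo dimer (k = 115 /M/s)
    substrate + coupling partner → single product + by-product (k = 1420 /M/s)
    gas ⇌ coupling partner, rate k3*(csat - [coupling partner]) (kL = 5.77 /s)
    coupling partner + single product → double product + by-product (k = 138 /M/s)
    coupling partner ⇌ dormant form (K = 7.10, k = 0.0168 /s)
    coupling partner + double product → triple product + by-product (k = 90.3 /M/s)

By 0.734 min the flask's substrate had fallen to 5.46 %, having gone to single product, part of that already further on to 9.20 % of double product and 0.569 % of triple product, and to 28.6 % of homo dimer, which counts as the two substrate it holds. From then to 2.00 min coupling partner stood at 0.0378 mM, and single product went on to double product in a pseudo-first-order loss, leaving in the flask 41.7 % of single product, 24.4 % of double product and 5.14 % of triple product at 2.00 min. Our half-life, read from the south-west run and counted from the flask's peak, gives 41.9 % of single product there.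

For the same flask read at 8.0 min, the count is 2.43 half-lives, which gives 10.4 %. The computed amount is 6.37 %, less than our count.

The earlier runs and the new flask are calculated with constants of no real substance, noise included.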